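(Flavan numbering; rings A/C = chroman, ring B = C1'–C6', ring D = pyran O1''–C4'' fused to ring B at C3'–C4'.) Kazinol H ⇒ MOM ether 19 (5'-OH freed last) ⇒ 7-O-prenyl flavan 17 by aromatic Claisen rearrangement, which makes the C6 bond of the 2-methylbut-3-en-2-yl group and frees 7-OH.
Ring C of 17 ⇒ (S)-bromo carbinol 16 by copper-catalysed O1–C8a aryl ether formation; 16 ⇒ ketone 15 by asymmetric transfer hydrogenation; 15 ⇒ ring-A aldehyde 12 + ring-B/D methyl ketone 10 by Claisen–Schmidt condensation and conjugate reduction.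
Ring D of 10 ⇒ salicylaldehyde 7 + 2-methylprop-1-enylboronic acid: borono-Mannich reaction, loss of amine and oxa-6π-electrocyclisation in one pot make the C4''=C3'' and O1''–C2'' bonds together; 7 ⇒ acetophenone 1 by bromination and prenylation at C2' and formylation at C3'.
Enabling feature: on ring B the formyl carbon at C3' has a single ortho hydroxyl, O4'–H (O5' is an ether, C2' carries the prenyl group), so only O4' can carry boron to the iminium carbon and then become ring oxygen O1''; closing ring D before C2 exists also keeps every later intermediate free of a 4'-OH para to the benzylic C2–O1 bond.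
Rings A and B come from the two aromatic starting materials; ring D is formed first (step 6), ring C second (step 11).

Key step: step 6

Assumption: 1, 11, tributyl(3-methylbut-2-en-1-yl)stannane and 2-methylprop-1-en-1-ylboronic acid are taken as commercial, and ring bromination of 2 is taken to follow the para-to-alkoxy, ortho-to-acyl pattern of 3,4-dialkoxy aryl ketones.

Step 1
Reactants: 1 1-(3-hydroxy-4-methoxyphenyl)ethanone
Product: 2 1-[4-methoxy-3-(methoxymethoxy)phenyl]ethanone
Conditions: MOMCl, i-Pr2NEt, CH2Cl2, 0 °C to rt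
Reagents that add atoms: chloromethyl methyl ether, COCCl
Why: Williamson-type O-alkylation (MOM ether formation) of the only phenol; an acetal ether neither migrates to a neighbouring phenoxide nor binds magnesium as a phenoxide would, so O5' stays silent until the last step.

Step 2
Reactants: 2 1-[4-methoxy-3-(methoxymethoxy)phenyl]ethanone
Product: 3 1-[2-bromo-4-methoxy-5-(methoxymethoxy)phenyl]ethanone
Conditions: NBS, MeCN, rt, dark
Reagents that add atoms: N-bromosuccinimide, O=C1CCC(=O)N1Br
Why: Electrophilic aromatic bromination: the position para to the MOM-oxy group (C2', ortho to acetyl) is the most activated because the 4'-methoxy group is engaged in push–pull conjugation with the para-acetyl group, and NBS without acid leaves the ketone α-position and the acetal alone.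

Step 3
Reactants: 3 1-[2-bromo-4-methoxy-5-(methoxymethoxy)phenyl]ethanone
Product: 4 1-[4-methoxy-5-(methoxymethoxy)-2-(3-methylbut-2-en-1-yl)phenyl]ethanone
Conditions: Pd(PPh3)4 (5 mol %), tributyl(3-methylbut-2-en-1-yl)stannane, DMF, 90 °C; aq. KF work-up
Reagents that add atoms: tributyl(3-methylbut-2-en-1-yl)stannane, CCCC[Sn](CCCC)(CCCC)CC=C(C)C
Why: Stille coupling: oxidative addition of zerovalent palladium is helped by the ortho-acetyl group and carbon–carbon bond formation at the unsubstituted terminus of the allyl unit should give the linear 3-methylbut-2-enyl arene, the ketone being inert to the stannane.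

Step 4
Reactants: 4 1-[4-methoxy-5-(methoxymethoxy)-2-(3-methylbut-2-en-1-yl)phenyl]ethanone
Product: 5 1-[4-hydroxy-5-(methoxymethoxy)-2-(3-methylbut-2-en-1-yl)phenyl]ethanone
Conditions: NaSEt, DMF, 110 °C; then dilute aq. HCl to pH 5
Reagents that add atoms: none
Why: Nucleophilic demethylation (SN2 at the methyl carbon by thiolate): only the methoxy group para to the acetyl group releases a stabilised phenoxide, while the MOM acetal and the prenyl group do not react with thiolate.

Step 5
Reactants: 5 1-[4-hydroxy-5-(methoxymethoxy)-2-(3-methylbut-2-en-1-yl)phenyl]ethanone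
Product: 7 3-acetyl-6-hydroxy-5-(methoxymethoxy)-2-(3-methylbut-2-en-1-yl)benzaldehyde, via ortho-hydroxymethyl phenol 6 (not isolated)
Conditions: MgCl2, Et3N, (CH2O)n, MeCN, 80 °C
Reagents that add atoms: formaldehyde (as paraformaldehyde), C=O
Why: Magnesium-mediated ortho-formylation (Casnati–Skattebøl reaction): formaldehyde bound to the magnesium phenoxide of O4' is delivered to C3', the only free ortho carbon, the hydroxymethyl phenol 6 is oxidised in situ by a second formaldehyde (hydride transfer), and the acetyl group is not enolised because it is part of a vinylogous phenoxide.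

Step 6
Reactants: 7 3-acetyl-6-hydroxy-5-(methoxymethoxy)-2-(3-methylbut-2-en-1-yl)benzaldehyde
Product: 10 1-[8-(methoxymethoxy)-2,2-dimethyl-5-(3-methylbut-2-en-1-yl)-2H-chromen-6-yl]ethanone, via benzylic amine 8 (not isolated), via ortho-quinone methide 9 (not isolated)
Conditions: 2-methylprop-1-en-1-ylboronic acid (1.5 equiv), Bn2NH (0.3 equiv), 1,4-dioxane, 90 °C
Reagents that add atoms: 2-methylprop-1-en-1-ylboronic acid, CC(C)=CB(O)O
Why: Dibenzylamine and the formyl group of 7 give an iminium ion, the neighbouring O4' phenoxide binds the boronic acid as a tetracoordinate boronate and the 2-methylprop-1-enyl group migrates from boron to the iminium carbon through a six-membered transition state (C4''–C3'' bond, amine 8), 8 then loses dibenzylamine at 90 °C to give the ortho-quinone methide 9, and oxa-6π-electrocyclisation of 9 forms the O1''–C2'' bond and frees the amine for the next turn. The closest known reaction is the amine-catalysed condensation of salicylaldehydes with alkenylboronic acids to 2H-chromenes (Petasis borono-Mannich reaction followed by amine elimination), here with a β,β-dimethyl alkenylboronic acid. Ring D closes by a thermal disrotatory 6π-electrocyclisation of the 1-oxatriene in 9, driven by rearomatisation of ring B. No stereocentre is formed, because C2'' carries two methyl groups and the stereocentre of 8 is lost in 9. The step must use the formyl and not the acetyl group and must close onto O4' only: the acetyl group has no ortho hydroxyl to carry boron, O5' is an ether, and the prenyl group on C2' pushes the dienyl arm of 9 toward the carbonyl oxygen, the geometry needed for closure. Attack of the prenyl alkene on the iminium ion is the conceivable side reaction, but the intramolecular boron-to-carbon transfer should be faster.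

Step 7
Reactants: 11 2-bromo-4-hydroxybenzaldehyde
Product: 12 2-bromo-4-[(3-methylbut-2-en-1-yl)oxy]benzaldehyde
Conditions: 1-bromo-3-methylbut-2-ene, K2CO3, DMF, rt
Reagents that add atoms: 1-bromo-3-methylbut-2-ene, CC(C)=CCBr
Why: Williamson ether synthesis: the phenoxide of 11 (the only acidic site) displaces bromide from the primary allylic bromide at oxygen.

Step 8
Reactants: 10 1-[8-(methoxymethoxy)-2,2-dimethyl-5-(3-methylbut-2-en-1-yl)-2H-chromen-6-yl]ethanone; 12 2-bromo-4-[(3-methylbut-2-en-1-yl)oxy]benzaldehyde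
Product: 14 (E)-3-{2-bromo-4-[(3-methylbut-2-en-1-yl)oxy]phenyl}-1-[8-(methoxymethoxy)-2,2-dimethyl-5-(3-methylbut-2-en-1-yl)-2H-chromen-6-yl]prop-2-en-1-one, via aldol adduct 13 (not isolated)
Conditions: KOH, EtOH/H2O, rt
Reagents that add atoms: none
Why: Claisen–Schmidt condensation (crossed aldol then E1cB dehydration of 13): 10 is the only enolisable partner and 12 the only aldehyde, the conjugated enone forms as the E isomer, and the MOM ether, the aryl bromide, both prenyl units and ring D tolerate aqueous-ethanolic hydroxide.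

Step 9
Reactants: 14 (E)-3-{2-bromo-4-[(3-methylbut-2-en-1-yl)oxy]phenyl}-1-[8-(methoxymethoxy)-2,2-dimethyl-5-(3-methylbut-2-en-1-yl)-2H-chromen-6-yl]prop-2-en-1-one
Product: 15 3-{2-bromo-4-[(3-methylbut-2-en-1-yl)oxy]phenyl}-1-[8-(methoxymethoxy)-2,2-dimethyl-5-(3-methylbut-2-en-1-yl)-2H-chromen-6-yl]propan-1-one
Conditions: Cu(OAc)2·H2O (5 mol %), 1,2-bis(diphenylphosphino)benzene (5 mol %), (EtO)2MeSiH, t-BuOH, toluene, rt
Reagents that add atoms: none
Why: Copper hydride-catalysed conjugate reduction (Stryker-type): the copper hydride adds only to the β-carbon of the enone and tert-butanol protonates the copper enolate, so that the ketone, the aryl bromide, the ring-D double bond and the two trisubstituted alkenes are kept.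

Step 10
Reactants: 15 3-{2-bromo-4-[(3-methylbut-2-en-1-yl)oxy]phenyl}-1-[8-(methoxymethoxy)-2,2-dimethyl-5-(3-methylbut-2-en-1-yl)-2H-chromen-6-yl]propan-1-one
Product: 16 (1S)-3-{2-bromo-4-[(3-methylbut-2-en-1-yl)oxy]phenyl}-1-[8-(methoxymethoxy)-2,2-dimethyl-5-(3-methylbut-2-en-1-yl)-2H-chromen-6-yl]propan-1-ol
Conditions: RuCl(p-cymene)[(S,S)-TsDPEN] (2 mol %), HCO2Na, H2O/i-PrOH (1:1), 40 °C
Reagents that add atoms: none
Why: Noyori asymmetric transfer hydrogenation: the (S,S)-TsDPEN ruthenium hydride transfers hydride and proton to the ketone face that places the aryl group next to the η6-arene ligand, which gives the (S)-carbinol as for acetophenone (priorities OH > aryl > CH2 are alike) and sets the only stereocentre under near-neutral conditions that spare the alkenes, the bromide and the acid-labile prenyl ether.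

Step 11
Reactants: 16 (1S)-3-{2-bromo-4-[(3-methylbut-2-en-1-yl)oxy]phenyl}-1-[8-(methoxymethoxy)-2,2-dimethyl-5-(3-methylbut-2-en-1-yl)-2H-chromen-6-yl]propan-1-ol
Product: 17 (2S)-2-[8-(methoxymethoxy)-2,2-dimethyl-5-(3-methylbut-2-en-1-yl)-2H-chromen-6-yl]-7-[(3-methylbut-2-en-1-yl)oxy]-3,4-dihydro-2H-chromene
Conditions: CuI (10 mol %), 3,4,7,8-tetramethyl-1,10-phenanthroline (20 mol %), Cs2CO3, toluene, 110 °C, argon
Reagents that add atoms: none
Why: Copper-catalysed intramolecular Ullmann-type etherification (alkoxide arylation, closure of ring C as a six-membered ring at the O1–C8a bond): the C2–O bond is never broken, so the configuration is retained and remains S (O1 > C1' > C3), and 110 °C is below the onset of the Claisen rearrangement of the prenyl ether.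

Step 12
Reactants: 17 (2S)-2-[8-(methoxymethoxy)-2,2-dimethyl-5-(3-methylbut-2-en-1-yl)-2H-chromen-6-yl]-7-[(3-methylbut-2-en-1-yl)oxy]-3,4-dihydro-2H-chromene
Product: 19 (2S)-2-[8-(methoxymethoxy)-2,2-dimethyl-5-(3-methylbut-2-en-1-yl)-2H-chromen-6-yl]-6-(2-methylbut-3-en-2-yl)-3,4-dihydro-2H-chromen-7-ol, via cyclohexadienone 18 (not isolated)
Conditions: N,N-diethylaniline, 180 °C, sealed tube under argon
Reagents that add atoms: none
Why: Aromatic Claisen rearrangement ([3,3]-sigmatropic shift through a chair transition state to dienone 18, then tautomerisation): the new bond is formed to C6, para to O1, rather than to C8, which lies between O1 and O7, for steric reasons and because a meta alkoxy group steers the migration away from itself, as known for 2-alkoxy-4-prenyloxy arenes; any C8 isomer would be removed by chromatography, and the neutral thermal conditions do not touch C2.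

Step 13
Reactants: 19 (2S)-2-[8-(methoxymethoxy)-2,2-dimethyl-5-(3-methylbut-2-en-1-yl)-2H-chromen-6-yl]-6-(2-methylbut-3-en-2-yl)-3,4-dihydro-2H-chromen-7-ol
Product: 21 Kazinol H [(2S)-2-[8-hydroxy-2,2-dimethyl-5-(3-methylbut-2-en-1-yl)-2H-chromen-6-yl]-6-(2-methylbut-3-en-2-yl)-3,4-dihydro-2H-chromen-7-ol], via bis-trimethylsilyl ether 20 (not isolated)
Conditions: TMSOTf, 2,2'-bipyridyl, MeCN, 0 °C to rt; then H2O
Reagents that add atoms: none
Why: Silyl triflate–bipyridyl cleavage of an aryl MOM ether (acetal exchange to the aryl silyl ether 20, hydrolysed on adding water): no protic acid is present, so the C2–O1 bond, a para-alkoxybenzylic ether, is not ionised (no racemisation) and ring D, the prenyl group and the 2-methylbut-3-en-2-yl phenol are not protonated.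

Compound list
1 | 1-(3-hydroxy-4-methoxyphenyl)ethanone | CC(=O)c1ccc(OC)c(O)c1 | starting material
2 | 1-[4-methoxy-3-(methoxymethoxy)phenyl]ethanone | CC(=O)c1ccc(OC)c(OCOC)c1 | intermediate
3 | 1-[2-bromo-4-methoxy-5-(methoxymethoxy)phenyl]ethanone | CC(=O)c1cc(OCOC)c(OC)cc1Br | intermediate
4 | 1-[4-methoxy-5-(methoxymethoxy)-2-(3-methylbut-2-en-1-yl)phenyl]ethanone | CC(=O)c1cc(OCOC)c(OC)cc1CC=C(C)C | intermediate
5 | 1-[4-hydroxy-5-(methoxymethoxy)-2-(3-methylbut-2-en-1-yl)phenyl]ethanone | CC(=O)c1cc(OCOC)c(O)cc1CC=C(C)C | intermediate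
6 | 1-[4-hydroxy-3-(hydroxymethyl)-5-(methoxymethoxy)-2-(3-methylbut-2-en-1-yl)phenyl]ethanone | CC(=O)c1cc(OCOC)c(O)c(CO)c1CC=C(C)C | intermediate
7 | 3-acetyl-6-hydroxy-5-(methoxymethoxy)-2-(3-methylbut-2-en-1-yl)benzaldehyde | CC(=O)c1cc(OCOC)c(O)c(C=O)c1CC=C(C)C | intermediate
8 | 1-[3-[1-(dibenzylamino)-3-methylbut-2-en-1-yl]-4-hydroxy-5-(methoxymethoxy)-2-(3-methylbut-2-en-1-yl)phenyl]ethanone (racemic) | CC(=O)c1cc(OCOC)c(O)c(C(C=C(C)C)N(Cc2ccccc2)Cc2ccccc2)c1CC=C(C)C | intermediate
9 | 4-acetyl-2-(methoxymethoxy)-5-(3-methylbut-2-en-1-yl)-6-(3-methylbut-2-en-1-ylidene)cyclohexa-2,4-dien-1-one | CC(=O)C1=C(CC=C(C)C)C(=CC=C(C)C)C(=O)C(OCOC)=C1 | intermediate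
10 | 1-[8-(methoxymethoxy)-2,2-dimethyl-5-(3-methylbut-2-en-1-yl)-2H-chromen-6-yl]ethanone | CC(=O)c1cc(OCOC)c2OC(C)(C)C=Cc2c1CC=C(C)C | intermediate
11 | 2-bromo-4-hydroxybenzaldehyde | O=Cc1ccc(O)cc1Br | starting material
12 | 2-bromo-4-[(3-methylbut-2-en-1-yl)oxy]benzaldehyde | O=Cc1ccc(OCC=C(C)C)cc1Br | intermediate
13 | 3-{2-bromo-4-[(3-methylbut-2-en-1-yl)oxy]phenyl}-3-hydroxy-1-[8-(methoxymethoxy)-2,2-dimethyl-5-(3-methylbut-2-en-1-yl)-2H-chromen-6-yl]propan-1-one (racemic) | O=C(CC(O)c1ccc(OCC=C(C)C)cc1Br)c1cc(OCOC)c2OC(C)(C)C=Cc2c1CC=C(C)C | intermediate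
14 | (E)-3-{2-bromo-4-[(3-methylbut-2-en-1-yl)oxy]phenyl}-1-[8-(methoxymethoxy)-2,2-dimethyl-5-(3-methylbut-2-en-1-yl)-2H-chromen-6-yl]prop-2-en-1-one | O=C(/C=C/c1ccc(OCC=C(C)C)cc1Br)c1cc(OCOC)c2OC(C)(C)C=Cc2c1CC=C(C)C | intermediate
15 | 3-{2-bromo-4-[(3-methylbut-2-en-1-yl)oxy]phenyl}-1-[8-(methoxymethoxy)-2,2-dimethyl-5-(3-methylbut-2-en-1-yl)-2H-chromen-6-yl]propan-1-one | O=C(CCc1ccc(OCC=C(C)C)cc1Br)c1cc(OCOC)c2OC(C)(C)C=Cc2c1CC=C(C)C | intermediate
16 | (1S)-3-{2-bromo-4-[(3-methylbut-2-en-1-yl)oxy]phenyl}-1-[8-(methoxymethoxy)-2,2-dimethyl-5-(3-methylbut-2-en-1-yl)-2H-chromen-6-yl]propan-1-ol | O[C@H](c1cc(OCOC)c2OC(C)(C)C=Cc2c1CC=C(C)C)CCc1ccc(OCC=C(C)C)cc1Br | intermediate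
17 | (2S)-2-[8-(methoxymethoxy)-2,2-dimethyl-5-(3-methylbut-2-en-1-yl)-2H-chromen-6-yl]-7-[(3-methylbut-2-en-1-yl)oxy]-3,4-dihydro-2H-chromene | CC(C)=CCOc1ccc2c(c1)O[C@H](c1cc(OCOC)c3OC(C)(C)C=Cc3c1CC=C(C)C)CC2 | intermediate
18 | (2S)-2-[8-(methoxymethoxy)-2,2-dimethyl-5-(3-methylbut-2-en-1-yl)-2H-chromen-6-yl]-6-(2-methylbut-3-en-2-yl)-2,3,4,6-tetrahydro-7H-chromen-7-one (both C6 epimers) | O=C1C=C2O[C@H](c3cc(OCOC)c4OC(C)(C)C=Cc4c3CC=C(C)C)CCC2=CC1C(C)(C)C=C | intermediate
19 | (2S)-2-[8-(methoxymethoxy)-2,2-dimethyl-5-(3-methylbut-2-en-1-yl)-2H-chromen-6-yl]-6-(2-methylbut-3-en-2-yl)-3,4-dihydro-2H-chromen-7-ol | C=CC(C)(C)c1cc2c(cc1O)O[C@H](c1cc(OCOC)c3OC(C)(C)C=Cc3c1CC=C(C)C)CC2 | intermediate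
20 | bis(trimethylsilyl) ether of 21 (silyl groups on O7 and O5') | C=CC(C)(C)c1cc2c(cc1O[Si](C)(C)C)O[C@H](c1cc(O[Si](C)(C)C)c3OC(C)(C)C=Cc3c1CC=C(C)C)CC2 | intermediate
21 | Kazinol H, (2S)-2-[8-hydroxy-2,2-dimethyl-5-(3-methylbut-2-en-1-yl)-2H-chromen-6-yl]-6-(2-methylbut-3-en-2-yl)-3,4-dihydro-2H-chromen-7-ol | C=CC(C)(C)c1cc2c(cc1O)O[C@H](c1cc(O)c3OC(C)(C)C=Cc3c1CC=C(C)C)CC2 | target

Total step count: 13. Longest linear sequence: 12 steps (1 to 21 through steps 1–6 and 8–13); step 7 is a one-step side branch.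

Steps most likely to fail

Step 5 (ortho-formylation). Carbon–carbon bond formation may stall because the magnesium ion is held in the O4'/O5' chelate and C3' is flanked by the prenyl group; on long heating formaldehyde may instead add to the prenyl alkene. The fallback sets out from 5 and forms the bond by boron-templated ortho-hydroxymethylation, adjusting the oxidation level separately. PhB(OH)2, paraformaldehyde and catalytic propionic acid in refluxing toluene with removal of water should give the cyclic aryl boronate 1-[8-(methoxymethoxy)-5-(3-methylbut-2-en-1-yl)-2-phenyl-4H-1,3,2-benzodioxaborinin-6-yl]ethanone F1. Exchange with propane-1,3-diol should release the hydroxymethyl phenol 6, isolated in this variant, and MnO2 in CH2Cl2 should oxidise its benzylic alcohol to 7, where the route is rejoined.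

Step 11 (ring C closure). Oxidative addition into the hindered aryl bromide may be slow, so that the benzylic alkoxide is consumed by elimination or oxidation, or the prenyl ether starts to rearrange at the temperature needed. The fallback sets out from 10 and closes ring C at the C2–O1 bond by substitution at carbon instead of at the O1–C8a bond. 2,4-Dihydroxybenzaldehyde, 1-bromo-3-methylbut-2-ene and KHCO3 in acetone should give 2-hydroxy-4-[(3-methylbut-2-en-1-yl)oxy]benzaldehyde F3 (the chelated 2-OH stays free). Claisen–Schmidt condensation of F3 with 10 (KOH, EtOH) should give (E)-3-{2-hydroxy-4-[(3-methylbut-2-en-1-yl)oxy]phenyl}-1-[8-(methoxymethoxy)-2,2-dimethyl-5-(3-methylbut-2-en-1-yl)-2H-chromen-6-yl]prop-2-en-1-one F4. Copper hydride conjugate reduction as in step 9 (extra silane, fluoride work-up) should give 3-{2-hydroxy-4-[(3-methylbut-2-en-1-yl)oxy]phenyl}-1-[8-(methoxymethoxy)-2,2-dimethyl-5-(3-methylbut-2-en-1-yl)-2H-chromen-6-yl]propan-1-one F5. Transfer hydrogenation with RuCl(p-cymene)[(R,R)-TsDPEN] should give (1R)-3-{2-hydroxy-4-[(3-methylbut-2-en-1-yl)oxy]phenyl}-1-[8-(methoxymethoxy)-2,2-dimethyl-5-(3-methylbut-2-en-1-yl)-2H-chromen-6-yl]propan-1-ol F6. Mitsunobu cyclisation of F6 (PPh3, DIAD, THF, 0 °C, high dilution) should proceed with inversion to 17, where the route is rejoined.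

Step 6 (key annulation). Iminium formation at the doubly flanked formyl group may be slow, or the iminium ion may be captured by the neighbouring prenyl alkene before the boron-to-carbon transfer. The fallback sets out from 5, so it also bypasses step 5, and builds ring D from the aryl ether side. O-Alkylation with 3-chloro-3-methylbut-1-yne (DBU, catalytic CuCl2, MeCN, 0 °C) should give 1-[5-(methoxymethoxy)-4-[(2-methylbut-3-yn-2-yl)oxy]-2-(3-methylbut-2-en-1-yl)phenyl]ethanone F2. Heating F2 in N,N-diethylaniline at 180 °C (propargyl Claisen rearrangement to C3', the only free ortho carbon, [1,5]-hydrogen shift and oxa-6π-electrocyclisation through 9) should give 10, where the route is rejoined.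

Further compounds
F1 | step 5 | 1-[8-(methoxymethoxy)-5-(3-methylbut-2-en-1-yl)-2-phenyl-4H-1,3,2-benzodioxaborinin-6-yl]ethanone | CC(=O)c1cc(OCOC)c2OB(c3ccccc3)OCc2c1CC=C(C)C
F2 | step 6 | 1-[5-(methoxymethoxy)-4-[(2-methylbut-3-yn-2-yl)oxy]-2-(3-methylbut-2-en-1-yl)phenyl]ethanone | CC(=O)c1cc(OCOC)c(OC(C)(C)C#C)cc1CC=C(C)C
F3 | step 11 | 2-hydroxy-4-[(3-methylbut-2-en-1-yl)oxy]benzaldehyde | O=Cc1ccc(OCC=C(C)C)cc1O
F4 | step 11 | (E)-3-{2-hydroxy-4-[(3-methylbut-2-en-1-yl)oxy]phenyl}-1-[8-(methoxymethoxy)-2,2-dimethyl-5-(3-methylbut-2-en-1-yl)-2H-chromen-6-yl]prop-2-en-1-one | O=C(/C=C/c1ccc(OCC=C(C)C)cc1O)c1cc(OCOC)c2OC(C)(C)C=Cc2c1CC=C(C)C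
F5 | step 11 | 3-{2-hydroxy-4-[(3-methylbut-2-en-1-yl)oxy]phenyl}-1-[8-(methoxymethoxy)-2,2-dimethyl-5-(3-methylbut-2-en-1-yl)-2H-chromen-6-yl]propan-1-one | O=C(CCc1ccc(OCC=C(C)C)cc1O)c1cc(OCOC)c2OC(C)(C)C=Cc2c1CC=C(C)C
F6 | step 11 | (1R)-3-{2-hydroxy-4-[(3-methylbut-2-en-1-yl)oxy]phenyl}-1-[8-(methoxymethoxy)-2,2-dimethyl-5-(3-methylbut-2-en-1-yl)-2H-chromen-6-yl]propan-1-ol | O[C@@H](c1cc(OCOC)c2OC(C)(C)C=Cc2c1CC=C(C)C)CCc1ccc(OCC=C(C)C)cc1O
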